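**Plan**

1. Retrosynthetic cuts, in order: the C3–O ester bond; the side-chain bond C1'=C2' (cross-metathesis, later saturated); the piperidine bond C3=C4 together with re-closure of C4=C1' to a cyclobutene (one ring-rearrangement metathesis); the enol ether CH2 (ester methylenation); C8a–N (reductive amination); C4a–C4 and C5–C1' ([2+2] of an enone with acetylene).
2. Forward: the carbocycle is bought as cyclohexenone, the cyclobutene is fused on, the nitrogen tether is attached, the piperidine closes as the cyclobutene opens, the side chain is joined to the vinyl group set free, and C3 is adjusted, acylated and deprotected.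
3. Enabling feature: C4 (on C4a) and C1' (on C5) are cis substituents on adjacent carbons of the carbocycle and N on C8a lies on the same face, so C4=C1' can be the double bond of a cis-fused cyclobutene whose metathetic opening hands C4 to the piperidine and leaves C1' as a vinyl handle.
4. Stereochemistry: C2 from L-alanine; C4a/C5 cis from the photocycloaddition (racemic, resolved as diastereomers at the amine stage); C8a from hydride attack on the convex face; C3 from face-selective ketone reduction followed by Mitsunobu inversion; C5' from (R)-2-propyloxirane.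

Key step: step 5

Remark: ketone 3 is made and used as the racemate and is resolved by the L-alanine unit in step 2, so at most half of 3 is carried on; lepadin numbering (N1, C2–C8a, side chain C1'–C8') is used for all bicyclic compounds.

**Route**

Step 1
Reactants: 1 cyclohex-2-en-1-one; 2 acetylene
Product: 3 (±)-cis-bicyclo[4.2.0]oct-7-en-2-one (racemate; the (1S,6R) enantiomer is the one carried on)
Conditions: hν (medium-pressure Hg lamp, Pyrex filter), acetylene-saturated acetone, −70 °C, stopped before full conversion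
Reagents that add atoms: none
Why: Enone–alkyne [2+2] photocycloaddition through the enone triplet should give the cyclobutene, which can only be cis-fused to the six-membered ring, so C1 and C6 are set as a racemic cis pair, while low temperature and partial conversion limit secondary photochemistry of the β,γ-unsaturated ketone.

Step 2
Reactants: 3 (±)-cis-bicyclo[4.2.0]oct-7-en-2-one; 4 L-alanine methyl ester hydrochloride
Product: 6 methyl N-[(1S,2R,6R)-bicyclo[4.2.0]oct-7-en-2-yl]-L-alaninate, via ketimine 5 (not isolated)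
Conditions: Et3N (1 equiv to 4), AcOH, NaBH(OAc)3, ClCH2CH2Cl, rt; chromatographic separation of the two all-cis diastereomers
Reagents that add atoms: none
Why: Direct reductive amination with a bulky acyloxyborohydride should reduce the iminium ion from the convex face anti to the cyclobutene, placing nitrogen cis to the four-membered ring, and because the alanine centre is fixed as S the two enantiomers of 3 should give separable diastereomers, of which the (1S,2R,6R) one is kept.

Step 3
Reactants: 6 methyl N-[(1S,2R,6R)-bicyclo[4.2.0]oct-7-en-2-yl]-L-alaninate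
Product: 7 methyl N-(tert-butoxycarbonyl)-N-[(1S,2R,6R)-bicyclo[4.2.0]oct-7-en-2-yl]-L-alaninate
Conditions: Boc2O (4 equiv, in portions), DMAP (0.2 equiv), MeCN, 60 °C
Reagents that add atoms: di-tert-butyl dicarbonate, CC(C)(C)OC(=O)OC(=O)OC(C)(C)C
Why: Carbamate formation on a secondary amine; the nitrogen is flanked by two branched carbons, so excess reagent, nucleophilic catalysis and heat are used, and no stereocentre is touched under these non-basic conditions.

Step 4
Reactants: 7 methyl N-(tert-butoxycarbonyl)-N-[(1S,2R,6R)-bicyclo[4.2.0]oct-7-en-2-yl]-L-alaninate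
Product: 8 tert-butyl [(1S,2R,6R)-bicyclo[4.2.0]oct-7-en-2-yl][(2S)-3-methoxybut-3-en-2-yl]carbamate
Conditions: Tebbe reagent (1.3 equiv), pyridine (cat.), THF–toluene, −40 → 0 °C; aq. NaOH; chromatography on Et3N-deactivated SiO2
Reagents that add atoms: Tebbe reagent, C[Al-]1(C)C[Ti]([Cl+]1)(C2C=CC=C2)C3C=CC=C3
Why: Tebbe methylenation of an ester to the methyl enol ether (carbonyl olefination by Cp2Ti=CH2); at −40 °C with only a weak Lewis base the ester carbonyl should trap the titanium methylidene faster than the strained alkene or the carbamate, and the reagent is not basic enough to epimerise the alanine-derived centre.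

Step 5
Reactants: 8 tert-butyl [(1S,2R,6R)-bicyclo[4.2.0]oct-7-en-2-yl][(2S)-3-methoxybut-3-en-2-yl]carbamate
Product: 10 tert-butyl (2S,4aR,5R,8aR)-5-ethenyl-3-methoxy-2-methyl-4a,5,6,7,8,8a-hexahydroquinoline-1(2H)-carboxylate, via ring-opened triene 9 (not isolated)
Conditions: Hoveyda–Grubbs II (10 mol%), ethylene (1 atm), toluene (0.01 M), 25 °C; then Ar purge, 1,4-benzoquinone (10 mol%), 70 °C
Reagents that add atoms: ethylene, C=C (terminal CH2 of the C5 vinyl group)
Why: Proposed new method: a ruthenium methylidene undergoes [2+2] cycloaddition and cycloreversion with the strained cyclobutene C4=C1' (ethenolysis to triene 9), and once ethylene is swept out the alkylidene formed at C4 adds to the 1,1-disubstituted enol ether of the N-tether with ruthenium on the terminal CH2, so that cycloreversion should give the C3=C4 enol ether and return Ru=CH2 instead of a Fischer carbene. The closest known reactions are ring-rearrangement metathesis of cyclobutenes onto tethered plain alkenes and ring-closing metathesis of an alkene onto a 2-alkoxy- or 2-silyloxyallyl group; using both in one operation on a substrate of this kind is the untested part. The one ring formed, the tetrahydropyridine N1–C2–C3=C4–C4a–C8a, arises by six-membered ring-closing metathesis across the carbamate nitrogen. No stereocentre is created: C2 comes from L-alanine and C4a, C5 and C8a are sp3 carbons of 8 that metathesis does not touch, so the all-cis arrangement of C4, C1' and N is carried over unchanged. The step needs closure from C4 (six-membered) and not from C1' (seven-membered), and neither ring-opening polymerisation nor catalyst arrest: the shorter tether and the greater stability of the six-membered ring should decide the first, while the ethylene stage turns every opened cyclobutene into the same triene whichever way the catalyst added, high dilution suppresses oligomers, and heat reactivates any alkoxycarbene formed at the enol ether terminus.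

Step 6
Reactants: 11 (R)-2-propyloxirane
Product: 12 (5R)-oct-1-en-5-ol
Conditions: allylMgBr (1.5 equiv), CuI (10 mol%), THF, −30 → 0 °C; H2O
Reagents that add atoms: allylmagnesium bromide, C=CC[Mg]Br
Why: Copper-catalysed SN2 opening of a terminal epoxide by an allyl Grignard reagent at the unsubstituted carbon, which leaves the (R) carbinol centre untouched.

Step 7
Reactants: 12 (5R)-oct-1-en-5-ol
Product: 13 tert-butyl(dimethyl){[(5R)-oct-1-en-5-yl]oxy}silane
Conditions: TBSCl, imidazole, DMF, rt
Reagents that add atoms: tert-butyldimethylsilyl chloride, CC(C)(C)[Si](C)(C)Cl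
Why: Standard silylation of a secondary alcohol, which masks the side-chain hydroxyl so that only the C3 hydroxyl is esterified later.

Step 8
Reactants: 10 tert-butyl (2S,4aR,5R,8aR)-5-ethenyl-3-methoxy-2-methyl-4a,5,6,7,8,8a-hexahydroquinoline-1(2H)-carboxylate; 13 tert-butyl(dimethyl){[(5R)-oct-1-en-5-yl]oxy}silane
Product: 14 tert-butyl (2S,4aR,5R,8aR)-5-[(1E,5R)-5-{[tert-butyl(dimethyl)silyl]oxy}oct-1-en-1-yl]-3-methoxy-2-methyl-4a,5,6,7,8,8a-hexahydroquinoline-1(2H)-carboxylate (E drawn; any Z isomer converges in step 10)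
Conditions: 13 (3 equiv), Hoveyda–Grubbs II (5 mol%), CH2Cl2, 40 °C
Reagents that add atoms: none
Why: Olefin cross-metathesis between the monosubstituted vinyl group of 10 and an excess of the unhindered terminal alkene 13 with loss of ethylene; the trisubstituted cyclic enol ether should be too hindered to engage the catalyst.

Step 9
Reactants: 14 tert-butyl (2S,4aR,5R,8aR)-5-[(1E,5R)-5-{[tert-butyl(dimethyl)silyl]oxy}oct-1-en-1-yl]-3-methoxy-2-methyl-4a,5,6,7,8,8a-hexahydroquinoline-1(2H)-carboxylate
Product: 15 tert-butyl (2S,4aS,5R,8aR)-5-[(1E,5R)-5-{[tert-butyl(dimethyl)silyl]oxy}oct-1-en-1-yl]-2-methyl-3-oxooctahydroquinoline-1(2H)-carboxylate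
Conditions: oxalic acid (5% aq.), THF, 0 °C
Reagents that add atoms: water, O
Why: Acid-catalysed enol ether hydrolysis (protonation at C4, hydration of the oxocarbenium ion, loss of methanol) under conditions mild enough for the Boc and TBS groups and short and cold enough to keep the α-amino ketone from epimerising at C2; it is run before hydrogenation so that the enol ether cannot be reduced to a methyl ether.

Step 10
Reactants: 15 tert-butyl (2S,4aS,5R,8aR)-5-[(1E,5R)-5-{[tert-butyl(dimethyl)silyl]oxy}oct-1-en-1-yl]-2-methyl-3-oxooctahydroquinoline-1(2H)-carboxylate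
Product: 16 tert-butyl (2S,4aS,5S,8aR)-5-[(5R)-5-{[tert-butyl(dimethyl)silyl]oxy}octyl]-2-methyl-3-oxooctahydroquinoline-1(2H)-carboxylate
Conditions: H2 (1 atm), 10% Pd/C, EtOAc, rt
Reagents that add atoms: none
Why: Heterogeneous catalytic hydrogenation of the disubstituted side-chain alkene; ketone, carbamate and silyl ether are inert under these neutral conditions and no stereocentre is formed.

Step 11
Reactants: 16 tert-butyl (2S,4aS,5S,8aR)-5-[(5R)-5-{[tert-butyl(dimethyl)silyl]oxy}octyl]-2-methyl-3-oxooctahydroquinoline-1(2H)-carboxylate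
Product: 17 tert-butyl (2S,3S,4aS,5S,8aR)-5-[(5R)-5-{[tert-butyl(dimethyl)silyl]oxy}octyl]-3-hydroxy-2-methyloctahydroquinoline-1(2H)-carboxylate
Conditions: L-Selectride, THF, −78 °C; H2O
Reagents that add atoms: none
Why: Diastereoselective hydride reduction of an N-Boc 2-alkylpiperidin-3-one: allylic 1,3-strain with the carbamate holds the C2 methyl axial, so the bulky hydride should add to the C3 carbonyl from the face opposite the methyl and give the 2,3-cis (3S) alcohol.

Step 12
Reactants: 18 (2E)-hex-2-enal
Product: 20 (2E,4E)-octa-2,4-dienoic acid, via hexenylidenemalonic acid 19 (not isolated)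
Conditions: malonic acid (1.5 equiv), pyridine, piperidine (cat.), 90 °C
Reagents that add atoms: malonic acid, OC(=O)CC(=O)O
Why: Knoevenagel–Doebner condensation of an enal with malonic acid followed by decarboxylation in pyridine, which should give the thermodynamically favoured (2E,4E)-dienoic acid.

Step 13
Reactants: 17 tert-butyl (2S,3S,4aS,5S,8aR)-5-[(5R)-5-{[tert-butyl(dimethyl)silyl]oxy}octyl]-3-hydroxy-2-methyloctahydroquinoline-1(2H)-carboxylate; 20 (2E,4E)-octa-2,4-dienoic acid
Product: 21 tert-butyl (2S,3R,4aS,5S,8aR)-5-[(5R)-5-{[tert-butyl(dimethyl)silyl]oxy}octyl]-2-methyl-3-{[(2E,4E)-octa-2,4-dienoyl]oxy}octahydroquinoline-1(2H)-carboxylate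
Conditions: PPh3, DIAD, toluene, 0 °C → rt
Reagents that add atoms: none
Why: Mitsunobu esterification: the equatorial C3 hydroxyl is activated as an alkoxyphosphonium ion and displaced by the dienoate from the opposite face (SN2), inverting C3 to the R configuration trans to the C2 methyl, while the carbamate cannot participate because only a bridged ring could result.

Step 14
Reactants: 21 tert-butyl (2S,3R,4aS,5S,8aR)-5-[(5R)-5-{[tert-butyl(dimethyl)silyl]oxy}octyl]-2-methyl-3-{[(2E,4E)-octa-2,4-dienoyl]oxy}octahydroquinoline-1(2H)-carboxylate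
Product: 23 lepadin H, via N-deprotected silyl ether 22 (not isolated)
Conditions: TFA/CH2Cl2/H2O (10:10:1), 0 °C → rt; aq. NaHCO3
Reagents that add atoms: none
Why: Acidolysis removes the Boc group with loss of 2-methylpropene and carbon dioxide and the aqueous acid then cleaves the secondary TBS ether, while the dienoate ester and all stereocentres should be stable to these conditions.

**Compound list**

1 | cyclohex-2-en-1-one | O=C1C=CCCC1 | starting material
2 | acetylene | C#C | starting material
3 | (±)-cis-bicyclo[4.2.0]oct-7-en-2-one (racemate; (1S,6R) enantiomer drawn) | O=C1CCC[C@@H]2C=C[C@H]12 | intermediate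
4 | L-alanine methyl ester hydrochloride | C[C@H](N)C(=O)OC.Cl | starting material
5 | methyl (2S)-2-{[(1S,6R)-bicyclo[4.2.0]oct-7-en-2-ylidene]amino}propanoate | COC(=O)[C@H](C)N=C1CCC[C@@H]2C=C[C@H]12 | intermediate (not isolated)
6 | methyl N-[(1S,2R,6R)-bicyclo[4.2.0]oct-7-en-2-yl]-L-alaninate | COC(=O)[C@H](C)N[C@@H]1CCC[C@@H]2C=C[C@H]12 | intermediate
7 | methyl N-(tert-butoxycarbonyl)-N-[(1S,2R,6R)-bicyclo[4.2.0]oct-7-en-2-yl]-L-alaninate | COC(=O)[C@H](C)N(C(=O)OC(C)(C)C)[C@@H]1CCC[C@@H]2C=C[C@H]12 | intermediate
8 | tert-butyl [(1S,2R,6R)-bicyclo[4.2.0]oct-7-en-2-yl][(2S)-3-methoxybut-3-en-2-yl]carbamate | C=C(OC)[C@H](C)N(C(=O)OC(C)(C)C)[C@@H]1CCC[C@@H]2C=C[C@H]12 | intermediate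
9 | tert-butyl [(1R,2S,3R)-2,3-diethenylcyclohexyl][(2S)-3-methoxybut-3-en-2-yl]carbamate | C=C(OC)[C@H](C)N(C(=O)OC(C)(C)C)[C@@H]1CCC[C@H](C=C)[C@@H]1C=C | intermediate (not isolated)
10 | tert-butyl (2S,4aR,5R,8aR)-5-ethenyl-3-methoxy-2-methyl-4a,5,6,7,8,8a-hexahydroquinoline-1(2H)-carboxylate | COC1=C[C@H]2[C@@H](C=C)CCC[C@H]2N(C(=O)OC(C)(C)C)[C@H]1C | intermediate
11 | (R)-2-propyloxirane | CCC[C@@H]1CO1 | starting material
12 | (5R)-oct-1-en-5-ol | CCC[C@@H](O)CCC=C | intermediate
13 | tert-butyl(dimethyl){[(5R)-oct-1-en-5-yl]oxy}silane | CCC[C@@H](O[Si](C)(C)C(C)(C)C)CCC=C | intermediate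
14 | tert-butyl (2S,4aR,5R,8aR)-5-[(1E,5R)-5-{[tert-butyl(dimethyl)silyl]oxy}oct-1-en-1-yl]-3-methoxy-2-methyl-4a,5,6,7,8,8a-hexahydroquinoline-1(2H)-carboxylate | COC1=C[C@H]2[C@@H](/C=C/CC[C@H](O[Si](C)(C)C(C)(C)C)CCC)CCC[C@H]2N(C(=O)OC(C)(C)C)[C@H]1C | intermediate
15 | tert-butyl (2S,4aS,5R,8aR)-5-[(1E,5R)-5-{[tert-butyl(dimethyl)silyl]oxy}oct-1-en-1-yl]-2-methyl-3-oxooctahydroquinoline-1(2H)-carboxylate | O=C1C[C@H]2[C@@H](/C=C/CC[C@H](O[Si](C)(C)C(C)(C)C)CCC)CCC[C@H]2N(C(=O)OC(C)(C)C)[C@H]1C | intermediate
16 | tert-butyl (2S,4aS,5S,8aR)-5-[(5R)-5-{[tert-butyl(dimethyl)silyl]oxy}octyl]-2-methyl-3-oxooctahydroquinoline-1(2H)-carboxylate | O=C1C[C@H]2[C@@H](CCCC[C@H](O[Si](C)(C)C(C)(C)C)CCC)CCC[C@H]2N(C(=O)OC(C)(C)C)[C@H]1C | intermediate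
17 | tert-butyl (2S,3S,4aS,5S,8aR)-5-[(5R)-5-{[tert-butyl(dimethyl)silyl]oxy}octyl]-3-hydroxy-2-methyloctahydroquinoline-1(2H)-carboxylate | O[C@H]1C[C@H]2[C@@H](CCCC[C@H](O[Si](C)(C)C(C)(C)C)CCC)CCC[C@H]2N(C(=O)OC(C)(C)C)[C@H]1C | intermediate
18 | (2E)-hex-2-enal | CCC/C=C/C=O | starting material
19 | 2-[(2E)-hex-2-en-1-ylidene]propanedioic acid | CCC/C=C/C=C(C(=O)O)C(=O)O | intermediate (not isolated)
20 | (2E,4E)-octa-2,4-dienoic acid | CCC/C=C/C=C/C(=O)O | intermediate
21 | tert-butyl (2S,3R,4aS,5S,8aR)-5-[(5R)-5-{[tert-butyl(dimethyl)silyl]oxy}octyl]-2-methyl-3-{[(2E,4E)-octa-2,4-dienoyl]oxy}octahydroquinoline-1(2H)-carboxylate | CCC/C=C/C=C/C(=O)O[C@@H]1C[C@H]2[C@@H](CCCC[C@H](O[Si](C)(C)C(C)(C)C)CCC)CCC[C@H]2N(C(=O)OC(C)(C)C)[C@H]1C | intermediate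
22 | (2S,3R,4aS,5S,8aR)-5-[(5R)-5-{[tert-butyl(dimethyl)silyl]oxy}octyl]-2-methyldecahydroquinolin-3-yl (2E,4E)-octa-2,4-dienoate | CCC/C=C/C=C/C(=O)O[C@@H]1C[C@H]2[C@@H](CCCC[C@H](O[Si](C)(C)C(C)(C)C)CCC)CCC[C@H]2N[C@H]1C | intermediate (not isolated)
23 | lepadin H, (2S,3R,4aS,5S,8aR)-5-[(5R)-5-hydroxyoctyl]-2-methyldecahydroquinolin-3-yl (2E,4E)-octa-2,4-dienoate | CCC/C=C/C=C/C(=O)O[C@@H]1C[C@H]2[C@@H](CCCC[C@H](O)CCC)CCC[C@H]2N[C@H]1C | target

**Step count**

Total: 14 steps. Longest linear sequence: 11 steps from cyclohex-2-en-1-one (steps 1–5, 8–11, 13, 14). The side chain takes two steps (6, 7) and the acid one (12).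

**Steps most likely to fail**

1. Step 5 (proposed new method). After the cyclobutene is opened, the catalyst may be held as an unreactive alkoxycarbene at the enol ether terminus, closure may start from the alkylidene at C1' (seven-membered ring), or the opened alkylidene may add to a second cyclobutene and give oligomers. The fallback uses only known reaction types and forms C3=C4 by carbonyl olefination instead of enol ether metathesis. It sets out from 7. Ethenolysis of the cyclobutene (Grubbs II, ethylene 1 atm, CH2Cl2, rt; ring-opening metathesis of a cyclobutene with ethylene) should give methyl N-(tert-butoxycarbonyl)-N-[(1R,2S,3R)-2,3-diethenylcyclohexyl]-L-alaninate F1. A titanium-alkylidene-mediated olefinic ester cyclisation (Takai–Utimoto reagent from TiCl4, Zn, PbCl2, TMEDA and 1,1-dibromoethane, THF, 65 °C) should then convert the C4 vinyl group into a titanium alkylidene that olefinates the ester carbonyl through the six-membered transition. This gives the cyclic methyl enol ether directly, and the route is rejoined at 10.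

2. Step 4. The titanium methylidene may add to the strained cyclobutene (titanacyclobutane formation, ring opening, oligomers) in competition with methylenation of the hindered ester. The fallback reverses the order of events and sets out from 7. Ethenolysis as above should give the divinyl ester methyl N-(tert-butoxycarbonyl)-N-[(1R,2S,3R)-2,3-diethenylcyclohexyl]-L-alaninate F2, which no longer holds a strained alkene. Tebbe methylenation of F2 at −40 °C should then give triene 9, now isolated. The route is rejoined at 9, which is closed to 10 under the second stage of step 5 (argon, 70 °C).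

3. Step 13. Activation of the hindered C3 carbinol, flanked by the axial C2 methyl and the carbamate, may stall at the alkoxyphosphonium stage with the weakly acidic dienoic acid, or turn into elimination toward C4. The fallback separates inversion from acylation and sets out from 17. Mitsunobu reaction with the smaller and more acidic 4-nitrobenzoic acid (PPh3, DIAD, toluene) should give tert-butyl (2S,3R,4aS,5S,8aR)-5-[(5R)-5-{[tert-butyl(dimethyl)silyl]oxy}octyl]-2-methyl-3-[(4-nitrobenzoyl)oxy]octahydroquinoline-1(2H)-carboxylate F3. Methanolysis (K2CO3, MeOH, rt) should give tert-butyl (2S,3R,4aS,5S,8aR)-5-[(5R)-5-{[tert-butyl(dimethyl)silyl]oxy}octyl]-3-hydroxy-2-methyloctahydroquinoline-1(2H)-carboxylate F4. Yamaguchi esterification of F4 with 20 (2,4,6-trichlorobenzoyl chloride, Et3N, DMAP, toluene) proceeds with retention, and the route is rejoined at 21.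

**Further compounds**

F1 | step 5 | methyl N-(tert-butoxycarbonyl)-N-[(1R,2S,3R)-2,3-diethenylcyclohexyl]-L-alaninate | COC(=O)[C@H](C)N(C(=O)OC(C)(C)C)[C@@H]1CCC[C@H](C=C)[C@@H]1C=C
F2 | step 4 | methyl N-(tert-butoxycarbonyl)-N-[(1R,2S,3R)-2,3-diethenylcyclohexyl]-L-alaninate | COC(=O)[C@H](C)N(C(=O)OC(C)(C)C)[C@@H]1CCC[C@H](C=C)[C@@H]1C=C
F3 | step 13 | tert-butyl (2S,3R,4aS,5S,8aR)-5-[(5R)-5-{[tert-butyl(dimethyl)silyl]oxy}octyl]-2-methyl-3-[(4-nitrobenzoyl)oxy]octahydroquinoline-1(2H)-carboxylate | O=C(O[C@@H]1C[C@H]2[C@@H](CCCC[C@H](O[Si](C)(C)C(C)(C)C)CCC)CCC[C@H]2N(C(=O)OC(C)(C)C)[C@H]1C)c1ccc(cc1)[N+](=O)[O-]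
F4 | step 13 | tert-butyl (2S,3R,4aS,5S,8aR)-5-[(5R)-5-{[tert-butyl(dimethyl)silyl]oxy}octyl]-3-hydroxy-2-methyloctahydroquinoline-1(2H)-carboxylate | O[C@@H]1C[C@H]2[C@@H](CCCC[C@H](O[Si](C)(C)C(C)(C)C)CCC)CCC[C@H]2N(C(=O)OC(C)(C)C)[C@H]1C
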